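**Retrosynthetic overview**

1. The central six-membered ring of the syn-tricyclo[4.2.1.1^{2,5}]deca-3,7-diene core (two C–C bonds, four stereocentres) is cut last: a retro-[4+4] gives two [1,5]-H-shift tautomers (11 and 12) of one C15 cyclopentadiene, the 1,10-seco-aromadendrane-type monomer of the presumed biogenesis.
2. The cyclopentadiene comes from a tertiary cyclopentenol by dehydration; its five-membered ring is made by a [4+1] union of a lactone carbonyl with (pent-2-ene-1,4-diyl)magnesium.
3. The seven-membered lactone, whose ring oxygen marks the future side-chain ketone, is the Baeyer–Villiger product of carone.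
4. Carone carries the cis gem-dimethylcyclopropane in the required absolute configuration and comes from (S)-carvone by conjugate reduction, HBr addition and 3-exo-tet enolate alkylation.
5. Ring order forward: cyclopropane, then lactone, then cyclopentene, then cyclopentadiene, then the central ring of the dimer.

Assumption: the presumed biogenesis is taken to be a face-to-face [4+4] cyclodimerisation of two [1,5]-H-shift tautomers of one cyclopentadiene; stereocentres that are erased later are carried as epimer mixtures and drawn without a label.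

**Route**

Step 1
Reactants: 1 (S)-(+)-carvone
Product: 2 (2S,5S)-2-methyl-5-(prop-1-en-2-yl)cyclohexan-1-one (trans-dihydrocarvone; minor 2R epimer carried along)
Conditions: LiBH(s-Bu)3 (lithium tri-sec-butylborohydride, 1.05 equiv), THF, −78 °C; then H2O
Reagents that add atoms: none
Why: Conjugate (1,4-) hydride reduction of the enone by a bulky trialkylborohydride leaves the isopropenyl group and the C-5 stereocentre untouched; the new C-2 centre forms as a mainly trans mixture and is erased in step 5, where it becomes the side-chain C=O.

Step 2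
Reactants: 2 (2S,5S)-dihydrocarvone
Product: 4 (1R,6S)-3,7,7-trimethylbicyclo[4.1.0]heptan-2-one (carone; C-3 epimer mixture), via bromo ketone 3 (not isolated)
Conditions: HBr (33% in AcOH), 0 °C; evaporate; KOH, MeOH, 0 °C to rt
Reagents that add atoms: none
Why: Markovnikov hydrobromination of the isopropenyl group is followed by intramolecular enolate C-alkylation (the classical dihydrocarvone-to-carone cyclisation); only the C-6 enolate can reach the tertiary bromide and the ring fusion can only form cis, so the (S)-carbon of carvone fixes both cyclopropane stereocentres.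

Step 3
Reactants: 4 (1R,6S)-carone
Product: 5 (1R,7S)-4,8,8-trimethyl-3-oxabicyclo[5.1.0]octan-2-one (C-4 epimer mixture)
Conditions: m-CPBA (2 equiv), NaHCO3, CH2Cl2, rt, 48 h
Reagents that add atoms: 3-chloroperoxybenzoic acid (m-CPBA), OOC(=O)c1cccc(Cl)c1
Why: Baeyer–Villiger oxidation in which the secondary alkyl carbon migrates in preference to cyclopropyl, so oxygen is inserted on the methyl-bearing side, the acyl carbon stays on the cyclopropane and the cyclopropane stereocentres are not touched.

Step 4
Reactants: 5 lactone (1R,7S)-4,8,8-trimethyl-3-oxabicyclo[5.1.0]octan-2-one; 6 (E)-penta-1,3-diene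
Product: 8 1-[(1R,3S)-3-(3-hydroxybutyl)-2,2-dimethylcyclopropyl]-2-methylcyclopent-3-en-1-ol (epimer mixture at the three carbinol and methine centres that are erased later), via magnesacyclopentene 7 (not isolated)
Conditions: Rieke magnesium powder (Mg*, 1.5 equiv), 6 (3 equiv), THF, rt, 8 h; then 5, −78 °C to reflux, 2 h; then H2O
Reagents that add atoms: none
Why: Rieke diene–magnesium [4+1] annulation, in which the (pent-2-ene-1,4-diyl)magnesium reagent adds through both termini to the ester carbonyl to give a cyclopent-3-en-1-ol while the ring oxygen leaves as the secondary alkoxide (an internal protecting group for the future ketone); the new ring carbinol and methyl-bearing carbons form unselectively and both become sp2 in step 6.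

Step 5
Reactants: 8 diol
Product: 9 4-[(1S,3R)-3-(1-hydroxy-2-methylcyclopent-3-en-1-yl)-2,2-dimethylcyclopropyl]butan-2-one
Conditions: (n-Pr4N)RuO4 (tetrapropylammonium perruthenate, 5 mol %), N-methylmorpholine N-oxide (1.5 equiv), 4 Å MS, CH2Cl2, rt
Reagents that add atoms: none
Why: Ley–Griffith oxidation turns the secondary alcohol into the methyl ketone under neutral conditions; the tertiary cyclopropyl carbinol cannot be oxidised and sees no acid.

Step 6
Reactants: 9 keto carbinol
Product: 12 4-[(1S,3R)-2,2-dimethyl-3-(2-methylcyclopenta-1,4-dien-1-yl)cyclopropyl]butan-2-one, via diene 10 (not isolated), via diene tautomer 11 (not isolated)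
Conditions: MeO2C–N(−)–SO2–N(+)Et3 (Burgess reagent, 1.3 equiv), PhMe (0.05 M), 60 °C, 2 h; basic alumina plug (pentane) under Ar; concentrate at 0 °C and use at once
Reagents that add atoms: none
Why: Burgess dehydration, in which the tertiary sulfamate loses an allylic ring hydrogen by syn-elimination within the ion pair before the cyclopropylcarbinyl centre can open, gives diene 10, and successive [1,5]-sigmatropic hydrogen shifts at 60 °C spread the material over the tautomers 10, 11 and 12 (comparable amounts expected), which are carried on together as one cold concentrate; no stereocentre is formed and the two ring centres of 9 are erased.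

Step 7
Reactants: 11 4-[(1S,3R)-2,2-dimethyl-3-(5-methylcyclopenta-1,4-dien-1-yl)cyclopropyl]butan-2-one; 12 4-[(1S,3R)-2,2-dimethyl-3-(2-methylcyclopenta-1,4-dien-1-yl)cyclopropyl]butan-2-one (one molecule of each, both from the concentrate of step 6)
Product: 13 (1S,2S,5S,6S)-1,3-dimethyl-4,8-bis[(1R,3S)-2,2-dimethyl-3-(3-oxobutyl)cyclopropyl]tricyclo[4.2.1.1^{2,5}]deca-3,7-diene (CNP0300925.1)
Conditions: neat tautomer mixture (about 4 M), thin film in a rotating quartz tube under Ar, hν (265 nm LED), −20 °C, to about 40% conversion; preparative HPLC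
Reagents that add atoms: none
Why: Proposed new method: at 265 nm the diene takes up more than 99% of the light (the ketone n–π* band is weak and the isolated alkenes of the product are transparent), and in the neat liquid a fraction of the excited dienes has a neighbour stacked face to face, so that the singlet pair can close by the photochemically allowed suprafacial–suprafacial [4π+4π] path, C-2 of 12 bonding to C-4 of 11 and C-4 of 12 to C-2 of 11 (ring C-1 carries the cyclopropane, C-3 is the CH2) with the two ring CH2 groups on one side, which gives the syn (sandwich) dimer with a boat central ring and both etheno bridges on one face and fixes the four bridgehead centres relative to one another in one event; this orientation puts a cyclopropyl over a methyl and not over the other cyclopropyl, the sense relative to the cyclopropanes is only weakly biased, and 13 is therefore expected in low yield beside its core-mirrored diastereomer, homo-dimers and Diels–Alder-type adducts, from which it is separated by HPLC; closest known chemistry is the singlet [4+4] photodimerisation of anthracenes and 2-pyridones and the [4+4] photoaddition of singlet-excited anthracenes and naphthalenes to cyclic 1,3-dienes such as cyclohexa-1,3-diene and furan, all of which give sandwich adducts.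

**Compound list**

1 | (S)-(+)-carvone, (5S)-2-methyl-5-(prop-1-en-2-yl)cyclohex-2-en-1-one | CC1=CC[C@@H](CC1=O)C(C)=C | starting material
2 | (2S,5S)-2-methyl-5-(prop-1-en-2-yl)cyclohexan-1-one (trans-dihydrocarvone, major epimer) | C[C@H]1CC[C@@H](CC1=O)C(C)=C | intermediate
3 | (2S,5S)-5-(2-bromopropan-2-yl)-2-methylcyclohexan-1-one | C[C@H]1CC[C@@H](CC1=O)C(C)(C)Br | intermediate
4 | (1R,6S)-3,7,7-trimethylbicyclo[4.1.0]heptan-2-one (carone, C-3 epimers) | CC1CC[C@H]2[C@@H](C1=O)C2(C)C | intermediate
5 | (1R,7S)-4,8,8-trimethyl-3-oxabicyclo[5.1.0]octan-2-one (C-4 epimers) | CC1CC[C@H]2[C@@H](C(=O)O1)C2(C)C | intermediate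
6 | (E)-penta-1,3-diene | C/C=C/C=C | starting material
7 | (pent-2-ene-1,4-diyl)magnesium, 2-methyl-1-magnesacyclopent-3-ene (THF solvate) | CC1C=CC[Mg]1 | intermediate
8 | 1-[(1R,3S)-3-(3-hydroxybutyl)-2,2-dimethylcyclopropyl]-2-methylcyclopent-3-en-1-ol | CC(O)CC[C@H]1[C@@H](C2(O)CC=CC2C)C1(C)C | intermediate
9 | 4-[(1S,3R)-3-(1-hydroxy-2-methylcyclopent-3-en-1-yl)-2,2-dimethylcyclopropyl]butan-2-one | CC(=O)CC[C@H]1[C@@H](C2(O)CC=CC2C)C1(C)C | intermediate
10 | 4-[(1S,3R)-2,2-dimethyl-3-(2-methylcyclopenta-1,3-dien-1-yl)cyclopropyl]butan-2-one | CC(=O)CC[C@H]1[C@@H](C2=C(C)C=CC2)C1(C)C | intermediate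
11 | 4-[(1S,3R)-2,2-dimethyl-3-(5-methylcyclopenta-1,4-dien-1-yl)cyclopropyl]butan-2-one | CC(=O)CC[C@H]1[C@@H](C2=CCC=C2C)C1(C)C | intermediate
12 | 4-[(1S,3R)-2,2-dimethyl-3-(2-methylcyclopenta-1,4-dien-1-yl)cyclopropyl]butan-2-one | CC(=O)CC[C@H]1[C@@H](C2=C(C)CC=C2)C1(C)C | intermediate
13 | CNP0300925.1, (1S,2S,5S,6S)-1,3-dimethyl-4,8-bis[(1R,3S)-2,2-dimethyl-3-(3-oxobutyl)cyclopropyl]tricyclo[4.2.1.1^{2,5}]deca-3,7-diene (syn isomer, boat central ring) | CC(=O)CC[C@H]1[C@@H](C2=C[C@@H]3C[C@@]2(C)[C@H]2C[C@@H]3C([C@@H]3[C@H](CCC(C)=O)C3(C)C)=C2C)C1(C)C | target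

**Step count and risks**

Total step count: 7. Longest linear sequence: 7 steps, from 1.

The three steps most likely to fail:

Step 7 is the weakest. The excited singlet of a cyclopentadiene lives far less than a nanosecond, so only dienes that already have a stacked neighbour can dimerise. Most excited molecules return to the ground state or close to bicyclo[2.1.0]pent-2-enes, which revert to the dienes on standing at room temperature. Any triplets that form give Diels–Alder-type and [2+2] dimers through bis-allyl biradicals, not the sandwich adduct. The pairs 11+11 and 12+12, pairs containing 10, the opposite stacking orientation and the opposite diene faces all compete, and an excited vinylcyclopropane can epimerise or open. A yield of 13 of a few per cent from an isomer mixture is the realistic expectation. The dienes and 13 must also stay below about 80 °C: cis-alkyl vinylcyclopropanes undergo the homodienyl 1,5-hydrogen shift, and 13 is a boat-held 1,5-diene that could undergo Cope rearrangement to a cyclobutane isomer. Fallback, a tethered intramolecular union in place of the bimolecular one: from 8, two molecules are joined through their secondary hydroxyls with i-Pr2SiCl2 (0.5 equiv, imidazole, DMF), the hindered tertiary carbinols staying free, to the bis-silyl ether F1. Double Burgess dehydration with equilibration gives the tethered bis(cyclopentadiene) F2. Irradiation (265 nm) at 0.005 M in pentane closes the 18-membered silicon-bridged adduct F3; at this dilution bimolecular Diels–Alder reaction is negligible, while the nine-atom tether keeps the two dienes within reach and raises the share of pre-stacked pairs. HF·pyridine in THF releases the diol F4. Oxidation with (n-Pr4N)RuO4 and N-methylmorpholine N-oxide comes back to the route at 13.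

Step 4 is second. The diene–magnesium annulation has not been run with penta-1,3-diene on a hindered cyclopropyl lactone, and 1,2-mode products (a β,γ-enone or a vinylcyclopropanol) may persist. Fallback, stepwise additions and metathesis: from 5, Me(MeO)NH·HCl/AlMe3 opens the lactone to the hydroxy Weinreb amide F5. But-2-enylmagnesium chloride (γ-attack, excess) gives the β,γ-unsaturated ketone F6. Allylmagnesium bromide gives the dienyl diol F7. Ring-closing metathesis with the second-generation Grubbs catalyst RuCl2(=CHPh)(PCy3)(H2IMes) in CH2Cl2 comes back to the route at 8.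

Step 3 is third. Baeyer–Villiger oxidation of a cyclopropyl ketone is slow, and forcing it with acid endangers the cyclopropane. Fallback, oxidative cleavage of an enol ether and relactonisation: from 4, LiN(i-Pr)2/Me3SiCl gives the silyl enol ether F8; enolisation goes toward the methyl-bearing carbon because the other α-carbon is the cyclopropane ring fusion. Ozonolysis (O3, CH2Cl2/MeOH, −78 °C; Me2S) gives the keto acid F9. NaBH4 gives the hydroxy acid F10. Yamaguchi lactonisation (2,4,6-trichlorobenzoyl chloride, Et3N, DMAP, PhMe, high dilution) comes back to the route at 5.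

Further compounds
F1 | step 7 | bis{4-[(1S,3R)-3-(1-hydroxy-2-methylcyclopent-3-en-1-yl)-2,2-dimethylcyclopropyl]butan-2-yloxy}di(propan-2-yl)silane | CC(CC[C@H]1[C@@H](C2(O)CC=CC2C)C1(C)C)O[Si](C(C)C)(C(C)C)OC(C)CC[C@H]1[C@@H](C2(O)CC=CC2C)C1(C)C
F2 | step 7 | tethered bis(cyclopentadiene), the di(propan-2-yl)silanediyl bis-ether drawn as the 12-type/11-type tautomer pair | CC(CC[C@H]1[C@@H](C2=C(C)CC=C2)C1(C)C)O[Si](C(C)C)(C(C)C)OC(C)CC[C@H]1[C@@H](C2=CCC=C2C)C1(C)C
F3 | step 7 | silicon-bridged [4+4] adduct (13 with its two C=O groups as CH–O joined through Si(i-Pr)2) | CC(O[Si]%10(C(C)C)C(C)C)CC[C@H]1[C@@H](C2=C[C@@H]3C[C@@]2(C)[C@H]2C[C@@H]3C([C@@H]3[C@H](CCC(C)O%10)C3(C)C)=C2C)C1(C)C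
F4 | step 7 | diol corresponding to 13, 4,4'-{[(1S,2S,5S,6S)-1,3-dimethyltricyclo[4.2.1.1^{2,5}]deca-3,7-diene-4,8-diyl]bis[(1S,3R)-2,2-dimethylcyclopropane-3,1-diyl]}di(butan-2-ol) | CC(O)CC[C@H]1[C@@H](C2=C[C@@H]3C[C@@]2(C)[C@H]2C[C@@H]3C([C@@H]3[C@H](CCC(C)O)C3(C)C)=C2C)C1(C)C
F5 | step 4 | (1R,3S)-3-(3-hydroxybutyl)-N-methoxy-N,2,2-trimethylcyclopropane-1-carboxamide | CC(O)CC[C@H]1[C@@H](C(=O)N(C)OC)C1(C)C
F6 | step 4 | 1-[(1R,3S)-3-(3-hydroxybutyl)-2,2-dimethylcyclopropyl]-2-methylbut-3-en-1-one | CC(O)CC[C@H]1[C@@H](C(=O)C(C)C=C)C1(C)C
F7 | step 4 | 4-[(1R,3S)-3-(3-hydroxybutyl)-2,2-dimethylcyclopropyl]-3-methylhepta-1,6-dien-4-ol | CC(O)CC[C@H]1[C@@H](C(O)(CC=C)C(C)C=C)C1(C)C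
F8 | step 3 | trimethyl{[(1R,6S)-3,7,7-trimethylbicyclo[4.1.0]hept-2-en-2-yl]oxy}silane | CC1=C(O[Si](C)(C)C)[C@@H]2[C@H](CC1)C2(C)C
F9 | step 3 | (1R,3S)-2,2-dimethyl-3-(3-oxobutyl)cyclopropane-1-carboxylic acid | CC(=O)CC[C@H]1[C@@H](C(O)=O)C1(C)C
F10 | step 3 | (1R,3S)-3-(3-hydroxybutyl)-2,2-dimethylcyclopropane-1-carboxylic acid | CC(O)CC[C@H]1[C@@H](C(O)=O)C1(C)C
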